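**Plan**

- Retrosynthesis: the enal (C15), the C9 methacrylate, the C1=C2 vinyl group and the C11=C13 methylene are unmasked last. The γ-lactone is then cut at O–C8 and C11–C7, and the carbocycle at C5–C6 and C9–C10.
- Forward: a Diels–Alder reaction builds ring C5–C10. C9 is raised to the ketone. A three-component annulation (enone, malonic half-ester dianion, I2) closes the lactone ring on C7/C8. The C9 carbinol, C13 methylene, vinyl group, methacrylate and aldehyde follow.
- Enabling feature: C8 (lactone O) and C7 (bearing C11) are the α- and β-carbons of the oxygenated ring carbon C9. At the ketone level, C9=O makes C7 electrophilic and C8 an enolate carbon, which iodine converts into an electrophile for the carboxylate.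
- Stereochemistry: catalyst-controlled endo Diels–Alder reaction (C5, C6, C10; C9 transiently), addition anti to the C6 ester (C7), tether-enforced cis fusion (C8), hydroxyl-directed hydride delivery from the C1 carbinol (C9).

Key step: step 10

Remark: locants are those of the elemane skeleton (ring C5–C10 with C10 quaternary; C1=C2 on C10; C3, C4, C15 on C5; C11–C13 in the lactone; oxygen on C6, C8, C9); "upper face" is the ring face carrying C1, and the SMILES give the absolute configuration.

**Step 1**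
Reactants: 1 methylglyoxal (2-oxopropanal, 40% aqueous); 2 ethyl 2-(triphenyl-λ5-phosphanylidene)propanoate
Product: 3 ethyl (2E)-2-methyl-4-oxopent-2-enoate
Conditions: CH2Cl2/H2O, 0 → 23 °C
Reagents that add atoms: none
Why: Wittig olefination of the aldehyde carbonyl (far more electrophilic than the ketone) by the stabilised α-methyl ylide should give the (E)-enoate with ester and acetyl trans, the geometry that later places the C10 methyl cis to the C5 side chain.

**Step 2**
Reactants: 3 ethyl (2E)-2-methyl-4-oxopent-2-enoate; 4 (1E,3E)-buta-1,3-diene-1,4-diyl diacetate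
Product: 5 ethyl 6-acetyl-2,5-diacetoxy-1-methylcyclohex-3-ene-1-carboxylate (1-methyl, 2-OAc, 5-OAc and 6-acetyl all cis, ester trans to them)
Conditions: 3,3-diphenyl-1-(2-methylphenyl)tetrahydro-1H,3H-pyrrolo[1,2-c][1,3,2]oxazaborole protonated with HN(SO2CF3)2 (20 mol%, catalyst enantiomer chosen to give 5), CH2Cl2, −40 → 23 °C
Reagents that add atoms: none
Why: In this Lewis acid catalysed Diels–Alder reaction the boron-bound acetyl group sits endo, so the (E,E)-diene places both acetoxy groups cis to the acetyl and methyl groups and trans to the ester, while the chiral oxazaborolidinium cation shields one face of the dienophile and should set C5, C6, C9 and C10 in the absolute sense shown (both catalyst enantiomers are available, and the one with this sense of induction is used).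

**Step 3**
Reactants: 5 ethyl 6-acetyl-2,5-diacetoxy-1-methylcyclohex-3-ene-1-carboxylate
Product: 6 ethyl 2,5-diacetoxy-1-methyl-6-(prop-1-en-2-yl)cyclohex-3-ene-1-carboxylate (configuration unchanged)
Conditions: Zn, CH2Br2, TiCl4, THF/CH2Cl2, 0 → 23 °C
Reagents that add atoms: dibromomethane, BrCBr
Why: Takai–Lombardo methylenation with the non-basic zinc–titanium methylene reagent should convert the methyl ketone into the isopropenyl group without epimerising C5 or eliminating the β-acetoxy group, and it leaves the esters untouched.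

**Step 4**
Reactants: 6 ethyl 2,5-diacetoxy-1-methyl-6-(prop-1-en-2-yl)cyclohex-3-ene-1-carboxylate
Product: 7 5-(hydroxymethyl)-5-methyl-6-(prop-1-en-2-yl)cyclohex-2-ene-1,4-diol (1-OH, 4-OH, 5-methyl and 6-isopropenyl cis, CH2OH trans)
Conditions: LiAlH4, THF, 0 → 23 °C; Rochelle salt work-up
Reagents that add atoms: none
Why: Hydride reduction of the hindered ester to the neopentyl carbinol, with cleavage of both acetates, should give the triol without touching any stereocentre.

**Step 5**
Reactants: 7 5-(hydroxymethyl)-5-methyl-6-(prop-1-en-2-yl)cyclohex-2-ene-1,4-diol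
Product: 8 2,2,4a-trimethyl-5-(prop-1-en-2-yl)-4a,5,6,8a-tetrahydro-4H-1,3-benzodioxin-6-ol (trans-fused; 4a-methyl, 5-isopropenyl, 6-OH and O1 cis)
Conditions: Me2C(OMe)2, pyridinium p-toluenesulfonate (cat.), acetone, 23 °C
Reagents that add atoms: 2,2-dimethoxypropane, COC(C)(C)OC
Why: In this acetalisation only the 1,3-related C1 and C9 hydroxyls can close a six-membered isopropylidene acetal, which leaves the C6 hydroxyl as the single free alcohol.

**Step 6**
Reactants: 8 2,2,4a-trimethyl-5-(prop-1-en-2-yl)-4a,5,6,8a-tetrahydro-4H-1,3-benzodioxin-6-ol; 9 angelic acid, (2Z)-2-methylbut-2-enoic acid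
Product: 10 2,2,4a-trimethyl-5-(prop-1-en-2-yl)-4a,5,6,8a-tetrahydro-4H-1,3-benzodioxin-6-yl (2Z)-2-methylbut-2-enoate
Conditions: 9, 2,4,6-trichlorobenzoyl chloride, Et3N, toluene, 23 °C; then 8, 80 °C
Reagents that add atoms: none
Why: Yamaguchi-type esterification through the mixed anhydride, run without a nucleophilic catalyst, should acylate the hindered C6 alcohol with retention at C6 and without Z-to-E isomerisation of the angeloyl group.

**Step 7**
Reactants: 10 2,2,4a-trimethyl-5-(prop-1-en-2-yl)-4a,5,6,8a-tetrahydro-4H-1,3-benzodioxin-6-yl (2Z)-2-methylbut-2-enoate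
Product: 11 4-hydroxy-5-(hydroxymethyl)-5-methyl-6-(prop-1-en-2-yl)cyclohex-2-en-1-yl (2Z)-2-methylbut-2-enoate
Conditions: AcOH/H2O/THF (3:1:1), 40 °C
Reagents that add atoms: none
Why: Mild acidic acetal hydrolysis should release the C1/C9 diol while the angelate and the allylic system survive.

**Step 8**
Reactants: 11 4-hydroxy-5-(hydroxymethyl)-5-methyl-6-(prop-1-en-2-yl)cyclohex-2-en-1-yl (2Z)-2-methylbut-2-enoate
Product: 12 5-(hydroxymethyl)-5-methyl-4-oxo-6-(prop-1-en-2-yl)cyclohex-2-en-1-yl (2Z)-2-methylbut-2-enoate (ester oxygen, isopropenyl and methyl cis; CH2OH trans)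
Conditions: activated MnO2 (excess), CH2Cl2, 23 °C
Reagents that add atoms: none
Why: Manganese dioxide oxidises only the allylic C9 alcohol and not the saturated neopentyl C1 alcohol, so it should give the C9 enone in which C7 is the β-carbon and C8 the α-carbon.

**Step 9**
Reactants: 12 5-(hydroxymethyl)-5-methyl-4-oxo-6-(prop-1-en-2-yl)cyclohex-2-en-1-yl (2Z)-2-methylbut-2-enoate
Product: 13 5-methyl-4-oxo-6-(prop-1-en-2-yl)-5-[(trimethylsilyloxy)methyl]cyclohex-2-en-1-yl (2Z)-2-methylbut-2-enoate
Conditions: Me3SiCl, imidazole, CH2Cl2, 0 °C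
Reagents that add atoms: chlorotrimethylsilane, C[Si](C)(C)Cl
Why: O-silylation masks the C1 hydroxyl so that no alkoxide can compete with the carboxylate for C8 in the annulation.

**Step 10**
Reactants: 13 5-methyl-4-oxo-6-(prop-1-en-2-yl)-5-[(trimethylsilyloxy)methyl]cyclohex-2-en-1-yl (2Z)-2-methylbut-2-enoate; 14 mono-tert-butyl malonate, 3-(tert-butoxy)-3-oxopropanoic acid
Product: 18 tert-butyl 6-(hydroxymethyl)-6-methyl-4-[(2Z)-2-methylbut-2-enoyloxy]-2,7-dioxo-5-(prop-1-en-2-yl)octahydro-1-benzofuran-3-carboxylate (cis-fused lactone on the upper face; C3 epimers), via lithium enolate carboxylate 15 (not isolated), via iodo ketone carboxylate 16 (not isolated), via silyl ether lactone 17 (not isolated)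
Conditions: 14, LiN(i-Pr)2 (2 equiv per 14), THF, −78 → 0 °C; 13, −78 °C; I2, THF, −78 → 23 °C; aq. Na2S2O3; 1 M aq. citric acid, 23 °C
Reagents that add atoms: none
Why: Proposed new method: the dilithium dianion of the malonic half ester adds through carbon to C7 of the enone (conjugate addition), the resulting C8=C9 lithium enolate is iodinated at C8, and the neighbouring lithium carboxylate displaces iodide in an intramolecular SN2 reaction, so that C11–C7 and O–C8 are formed in one flask from three components (enone, half ester, iodine). The closest known reaction types are conjugate additions of carboxylic acid dianions to enones, α-iodination of enolates, iodine-mediated Michael-initiated ring closures of 1,3-dicarbonyl compounds onto enones, and the oxidative lactonisation of 5-oxo acids with aryl-λ3-iodanes. The γ-lactone (O–C12–C11–C7–C8) closes in the 5-exo-tet mode. C7 is set by attack anti to the lower-face C6 angeloyloxy and C5 isopropenyl groups; C8 is set by the tether, because only the lower-face iodide (formed directly or by iodide exchange) can be displaced from the upper face, which enforces cis fusion; C11 forms unselectively and is erased in step 12. The step needs 1,4- over 1,2-addition (secured by the quaternary C10 beside the carbonyl and the stabilised nucleophile), iodination at C8 rather than C11 (the C11–H between an ester and a carboxylate is too weakly acidic to take over the enolate charge at −78 °C), and O- over C-alkylation (the carboxylate is the only anionic centre left once the enolate has been iodinated).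

**Step 11**
Reactants: 18 tert-butyl 6-(hydroxymethyl)-6-methyl-4-[(2Z)-2-methylbut-2-enoyloxy]-2,7-dioxo-5-(prop-1-en-2-yl)octahydro-1-benzofuran-3-carboxylate
Product: 19 tert-butyl 7-hydroxy-6-(hydroxymethyl)-6-methyl-4-[(2Z)-2-methylbut-2-enoyloxy]-2-oxo-5-(prop-1-en-2-yl)octahydro-1-benzofuran-3-carboxylate (7-OH on the lower face, trans to O1 and to CH2OH)
Conditions: Me4NBH(OAc)3, MeCN/AcOH (1:1), −30 → 0 °C
Reagents that add atoms: none
Why: In this hydroxyl-directed (Evans–Saksena type) reduction the acyloxyborohydride bound to the upper-face C1 hydroxyl delivers hydride intramolecularly to the upper face of the C9 carbonyl and should give the lower-face C9 alcohol, trans to the lactone oxygen at C8.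

**Step 12**
Reactants: 19 tert-butyl 7-hydroxy-6-(hydroxymethyl)-6-methyl-4-[(2Z)-2-methylbut-2-enoyloxy]-2-oxo-5-(prop-1-en-2-yl)octahydro-1-benzofuran-3-carboxylate
Product: 21 7-hydroxy-6-(hydroxymethyl)-6-methyl-3-methylidene-2-oxo-5-(prop-1-en-2-yl)octahydro-1-benzofuran-4-yl (2Z)-2-methylbut-2-enoate, via diol acid 20 (not isolated)
Conditions: ZnBr2, CH2Cl2, 23 °C; then 37% aq. CH2O, Et2NH, NaOAc, AcOH, dioxane, 23 → 70 °C
Reagents that add atoms: formaldehyde, C=O
Why: Lewis acid cleavage of the tert-butyl ester followed by decarboxylative Mannich methylenation (aminomethylation at C11, then loss of CO2 and amine) should give the exocyclic methylene regiospecifically and leaves C7 and C8 untouched.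

**Step 13**
Reactants: 21 7-hydroxy-6-(hydroxymethyl)-6-methyl-3-methylidene-2-oxo-5-(prop-1-en-2-yl)octahydro-1-benzofuran-4-yl (2Z)-2-methylbut-2-enoate
Product: 22 6-formyl-7-hydroxy-6-methyl-3-methylidene-2-oxo-5-(prop-1-en-2-yl)octahydro-1-benzofuran-4-yl (2Z)-2-methylbut-2-enoate
Conditions: 2,2,6,6-tetramethylpiperidin-1-oxyl (10 mol%), PhI(OAc)2, CH2Cl2, 23 °C
Reagents that add atoms: none
Why: Oxoammonium-mediated oxidation is selective for the primary C1 alcohol over the hindered secondary C9 alcohol and should give the aldehyde under non-basic conditions that avoid retro-aldol cleavage.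

**Step 14**
Reactants: 22 6-formyl-7-hydroxy-6-methyl-3-methylidene-2-oxo-5-(prop-1-en-2-yl)octahydro-1-benzofuran-4-yl (2Z)-2-methylbut-2-enoate
Product: 23 6-ethenyl-7-hydroxy-6-methyl-3-methylidene-2-oxo-5-(prop-1-en-2-yl)octahydro-1-benzofuran-4-yl (2Z)-2-methylbut-2-enoate
Conditions: Zn, CH2Br2, TiCl4, THF/CH2Cl2, 0 → 23 °C
Reagents that add atoms: dibromomethane, BrCBr
Why: Takai–Lombardo methylenation, which is non-basic and tolerates the free β-hydroxyl, the lactone and the enoates, should turn the neopentyl aldehyde into the C10 vinyl group.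

**Step 15**
Reactants: 23 6-ethenyl-7-hydroxy-6-methyl-3-methylidene-2-oxo-5-(prop-1-en-2-yl)octahydro-1-benzofuran-4-yl (2Z)-2-methylbut-2-enoate; 24 methacrylic anhydride
Product: 25 6-ethenyl-6-methyl-3-methylidene-7-[(2-methylprop-2-enoyl)oxy]-2-oxo-5-(prop-1-en-2-yl)octahydro-1-benzofuran-4-yl (2Z)-2-methylbut-2-enoate
Conditions: 24, 4-(dimethylamino)pyridine, Et3N, CH2Cl2, 23 → 40 °C
Reagents that add atoms: none
Why: Nucleophilic acyl-transfer catalysis (Steglich-type acylation) should esterify the remaining hindered C9 alcohol with retention of configuration.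

**Step 16**
Reactants: 25 6-ethenyl-6-methyl-3-methylidene-7-[(2-methylprop-2-enoyl)oxy]-2-oxo-5-(prop-1-en-2-yl)octahydro-1-benzofuran-4-yl (2Z)-2-methylbut-2-enoate
Product: 27 CNP0102441.1, (3aR,4S,5R,6S,7R,7aR)-6-ethenyl-6-methyl-3-methylidene-7-[(2-methylprop-2-enoyl)oxy]-2-oxo-5-(3-oxoprop-1-en-2-yl)octahydro-1-benzofuran-4-yl (2Z)-2-methylbut-2-enoate, via allylic alcohol 26 (not isolated)
Conditions: SeO2 (0.5 equiv), t-BuOOH, CH2Cl2, 0 → 23 °C; then MnO2 (excess), same flask, 23 °C
Reagents that add atoms: selenium dioxide, O=[Se]=O; tert-butyl hydroperoxide (terminal oxygen source), CC(C)(C)OO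
Why: Riley allylic oxidation (ene reaction followed by a [2,3]-shift) should attack the only electron-rich alkene bearing an allylic methyl, the isopropenyl group, and manganese dioxide should then take the allylic alcohol to the 2-substituted acrolein without touching the conjugated esters.

**Compound list**

1 | methylglyoxal (2-oxopropanal) | CC(=O)C=O | starting material
2 | ethyl 2-(triphenyl-λ5-phosphanylidene)propanoate | CCOC(=O)C(C)=P(c1ccccc1)(c1ccccc1)c1ccccc1 | starting material
3 | ethyl (2E)-2-methyl-4-oxopent-2-enoate | CCOC(=O)/C(C)=C/C(C)=O | intermediate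
4 | (1E,3E)-buta-1,3-diene-1,4-diyl diacetate | CC(=O)O/C=C/C=C/OC(C)=O | starting material
5 | ethyl 6-acetyl-2,5-diacetoxy-1-methylcyclohex-3-ene-1-carboxylate (1-Me, 2-OAc, 5-OAc, 6-acetyl cis; ester trans) | CCOC(=O)[C@@]1(C)[C@H](C(C)=O)[C@H](OC(C)=O)C=C[C@@H]1OC(C)=O | intermediate
6 | ethyl 2,5-diacetoxy-1-methyl-6-(prop-1-en-2-yl)cyclohex-3-ene-1-carboxylate | CCOC(=O)[C@@]1(C)[C@H](C(C)=C)[C@H](OC(C)=O)C=C[C@@H]1OC(C)=O | intermediate
7 | 5-(hydroxymethyl)-5-methyl-6-(prop-1-en-2-yl)cyclohex-2-ene-1,4-diol | OC[C@@]1(C)[C@H](C(C)=C)[C@H](O)C=C[C@@H]1O | intermediate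
8 | 2,2,4a-trimethyl-5-(prop-1-en-2-yl)-4a,5,6,8a-tetrahydro-4H-1,3-benzodioxin-6-ol (trans-fused) | CC1(C)OC[C@@]2(C)[C@H](C(C)=C)[C@H](O)C=C[C@@H]2O1 | intermediate
9 | angelic acid, (2Z)-2-methylbut-2-enoic acid | C/C=C(/C)C(=O)O | starting material
10 | 6-O-angelate of 8 | CC1(C)OC[C@@]2(C)[C@H](C(C)=C)[C@H](OC(=O)/C(C)=C\C)C=C[C@@H]2O1 | intermediate
11 | 4-hydroxy-5-(hydroxymethyl)-5-methyl-6-(prop-1-en-2-yl)cyclohex-2-en-1-yl (2Z)-2-methylbut-2-enoate | OC[C@@]1(C)[C@H](C(C)=C)[C@H](OC(=O)/C(C)=C\C)C=C[C@@H]1O | intermediate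
12 | 5-(hydroxymethyl)-5-methyl-4-oxo-6-(prop-1-en-2-yl)cyclohex-2-en-1-yl (2Z)-2-methylbut-2-enoate | OC[C@@]1(C)[C@H](C(C)=C)[C@H](OC(=O)/C(C)=C\C)C=CC1=O | intermediate
13 | trimethylsilyl ether of 12 | C[Si](C)(C)OC[C@@]1(C)[C@H](C(C)=C)[C@H](OC(=O)/C(C)=C\C)C=CC1=O | intermediate
14 | mono-tert-butyl malonate, 3-(tert-butoxy)-3-oxopropanoic acid | CC(C)(C)OC(=O)CC(=O)O | starting material
15 | dilithium enolate carboxylate of the C7 Michael adduct (not isolated) | [Li+].[Li+].C[Si](C)(C)OC[C@@]1(C)[C@H](C(C)=C)[C@H](OC(=O)/C(C)=C\C)[C@@H](C(C(=O)OC(C)(C)C)C(=O)[O-])C=C1[O-] | intermediate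
16 | lithium carboxylate of the C8 (lower-face) α-iodo ketone (not isolated) | [Li+].C[Si](C)(C)OC[C@@]1(C)[C@H](C(C)=C)[C@H](OC(=O)/C(C)=C\C)[C@@H](C(C(=O)OC(C)(C)C)C(=O)[O-])[C@H](I)C1=O | intermediate
17 | trimethylsilyl ether of keto lactone 18 (not isolated) | C[Si](C)(C)OC[C@@]1(C)[C@H](C(C)=C)[C@H](OC(=O)/C(C)=C\C)[C@H]2C(C(=O)OC(C)(C)C)C(=O)O[C@H]2C1=O | intermediate
18 | tert-butyl 6-(hydroxymethyl)-6-methyl-4-[(2Z)-2-methylbut-2-enoyloxy]-2,7-dioxo-5-(prop-1-en-2-yl)octahydro-1-benzofuran-3-carboxylate (cis-fused) | OC[C@@]1(C)[C@H](C(C)=C)[C@H](OC(=O)/C(C)=C\C)[C@H]2C(C(=O)OC(C)(C)C)C(=O)O[C@H]2C1=O | intermediate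
19 | tert-butyl 7-hydroxy-6-(hydroxymethyl)-6-methyl-4-[(2Z)-2-methylbut-2-enoyloxy]-2-oxo-5-(prop-1-en-2-yl)octahydro-1-benzofuran-3-carboxylate | OC[C@@]1(C)[C@H](C(C)=C)[C@H](OC(=O)/C(C)=C\C)[C@H]2C(C(=O)OC(C)(C)C)C(=O)O[C@H]2[C@@H]1O | intermediate
20 | 3-carboxylic acid corresponding to 19 (not isolated) | OC[C@@]1(C)[C@H](C(C)=C)[C@H](OC(=O)/C(C)=C\C)[C@H]2C(C(=O)O)C(=O)O[C@H]2[C@@H]1O | intermediate
21 | 7-hydroxy-6-(hydroxymethyl)-6-methyl-3-methylidene-2-oxo-5-(prop-1-en-2-yl)octahydro-1-benzofuran-4-yl (2Z)-2-methylbut-2-enoate | OC[C@@]1(C)[C@H](C(C)=C)[C@H](OC(=O)/C(C)=C\C)[C@H]2C(=C)C(=O)O[C@H]2[C@@H]1O | intermediate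
22 | 6-formyl-7-hydroxy-6-methyl-3-methylidene-2-oxo-5-(prop-1-en-2-yl)octahydro-1-benzofuran-4-yl (2Z)-2-methylbut-2-enoate | O=C[C@@]1(C)[C@H](C(C)=C)[C@H](OC(=O)/C(C)=C\C)[C@H]2C(=C)C(=O)O[C@H]2[C@@H]1O | intermediate
23 | 6-ethenyl-7-hydroxy-6-methyl-3-methylidene-2-oxo-5-(prop-1-en-2-yl)octahydro-1-benzofuran-4-yl (2Z)-2-methylbut-2-enoate | C=C[C@@]1(C)[C@H](C(C)=C)[C@H](OC(=O)/C(C)=C\C)[C@H]2C(=C)C(=O)O[C@H]2[C@@H]1O | intermediate
24 | methacrylic anhydride | CC(=C)C(=O)OC(=O)C(C)=C | starting material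
25 | 7-O-methacrylate of 23 | C=C[C@@]1(C)[C@H](C(C)=C)[C@H](OC(=O)/C(C)=C\C)[C@H]2C(=C)C(=O)O[C@H]2[C@@H]1OC(=O)C(=C)C | intermediate
26 | 5-(3-hydroxyprop-1-en-2-yl) analogue of 25 (not isolated) | C=C[C@@]1(C)[C@H](C(=C)CO)[C@H](OC(=O)/C(C)=C\C)[C@H]2C(=C)C(=O)O[C@H]2[C@@H]1OC(=O)C(=C)C | intermediate
27 | CNP0102441.1 | C=C[C@@]1(C)[C@H](C(=C)C=O)[C@H](OC(=O)/C(C)=C\C)[C@H]2C(=C)C(=O)O[C@H]2[C@@H]1OC(=O)C(=C)C | target

**Step count and risks**

Total step count: 16. Longest linear sequence: 16 steps (1 and 2 to 27).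

Steps most likely to fail:

1. Step 10 (labelled). The enolate charge may migrate from C8 to C11 before iodination, leading to iodination at the malonate carbon and C-alkylation (cyclopropane), or the dianion may act as a base instead of adding 1,4. Fallback from 13, using known reactions: di-tert-butyl malonate is added in a base-catalysed Michael reaction (KOt-Bu cat., THF) to give keto diester F1. ZnBr2 in CH2Cl2 then removes both tert-butyl groups and the silyl ether to give keto malonic acid F2. PhI(OH)OTs in CH2Cl2 lactonises one carboxyl onto the ketone α-carbon (oxidative lactonisation of a 5-oxo acid through its enol) to give lactone acid F3. Hydroxyl-directed reduction with Me4NBH(OAc)3 as in step 11 gives diol acid 20, where the route is rejoined at the second stage of step 12.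

2. Step 2. Bond formation at the fully substituted dienophile carbon against a doubly acetoxylated diene may be too slow, with erosion of endo and facial selectivity or loss of acetic acid from the β-acetoxy ketone. Fallback from 4: treatment with MeLi and then Me3SiCl gives the more electron-rich (1E,3E)-1,4-bis(trimethylsilyloxy)buta-1,3-diene F4, which is combined with 3 under the same catalyst (enantiomer as required) to give bis(silyl ether) adduct F5. Methylenation as in step 3 gives diene ester F6, and LiAlH4 reduction with a dilute acid work-up removes the silyl groups and returns triol 7.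

3. Step 16. Chemoselectivity among the allylic positions may be poor (the angelate and methacrylate methyls compete) and the product may over-oxidise. Fallback from 25: ene-type chlorination of the isopropenyl group with Ca(OCl)2 and CO2 in CH2Cl2/H2O gives allylic chloride F7, and a Kornblum-type oxidation with trimethylamine N-oxide in DMSO gives 27.

**Further compounds**

F1 | step 10 | di-tert-butyl malonate Michael adduct of 13 (keto diester) | C[Si](C)(C)OC[C@@]1(C)[C@H](C(C)=C)[C@H](OC(=O)/C(C)=C\C)[C@@H](C(C(=O)OC(C)(C)C)C(=O)OC(C)(C)C)CC1=O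
F2 | step 10 | keto malonic acid with free C1 hydroxyl | OC[C@@]1(C)[C@H](C(C)=C)[C@H](OC(=O)/C(C)=C\C)[C@@H](C(C(=O)O)C(=O)O)CC1=O
F3 | step 10 | cis-fused C9-keto lactone 3-carboxylic acid | OC[C@@]1(C)[C@H](C(C)=C)[C@H](OC(=O)/C(C)=C\C)[C@H]2C(C(=O)O)C(=O)O[C@H]2C1=O
F4 | step 2 | (1E,3E)-1,4-bis(trimethylsilyloxy)buta-1,3-diene | C[Si](C)(C)O/C=C/C=C/O[Si](C)(C)C
F5 | step 2 | ethyl 6-acetyl-1-methyl-2,5-bis(trimethylsilyloxy)cyclohex-3-ene-1-carboxylate (configuration as 5) | CCOC(=O)[C@@]1(C)[C@H](C(C)=O)[C@H](O[Si](C)(C)C)C=C[C@@H]1O[Si](C)(C)C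
F6 | step 2 | ethyl 1-methyl-6-(prop-1-en-2-yl)-2,5-bis(trimethylsilyloxy)cyclohex-3-ene-1-carboxylate | CCOC(=O)[C@@]1(C)[C@H](C(C)=C)[C@H](O[Si](C)(C)C)C=C[C@@H]1O[Si](C)(C)C
F7 | step 16 | 5-(3-chloroprop-1-en-2-yl) analogue of 25 | C=C[C@@]1(C)[C@H](C(=C)CCl)[C@H](OC(=O)/C(C)=C\C)[C@H]2C(=C)C(=O)O[C@H]2[C@@H]1OC(=O)C(=C)C
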